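**Plan**
- Retrosynthesis: the target is cut first at the bond between the aromatic ring and the isopropyl-bearing methine (Michael addition to isobutylidene syncarpic acid), then at the three phenol protecting groups and the aryl–hexanoyl bond, and last inside the isobutyl arm, at the bond from its benzylic methine to its CH2 group and at the C–H of the CH(CH3)2 end.
- Enabling feature: that arm is isobutene plus one hydrogen, and its methine is the benzylic end carbon of a 1-oxadiene, O=C–C=CH–Ar, made of one carbonyl of the tetramethylcyclohexanetrione ring and the exocyclic arylidene C=C bond.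
- Forward: formylation and Knoevenagel condensation give the arylidene trione; isobutene adds across the oxadiene and closes a 2,2-dimethyl-dihydropyran fused to the trione ring (the only ring made, and a temporary one); silane and acid then cut its tertiary C–O bond to leave the isobutyl group and the free enol.
- Hexanoylation and neutral debenzylation follow (benzyl ethers are used so that no Lewis acid is needed once free phenols and enols coexist), and the second trione arm is joined last.
- Stereochemistry: the isobutyl methine (R) comes from the chiral confined Brønsted acid in the cycloaddition and no later step breaks a bond to it; the isopropyl methine (R) comes from the chiral aluminium lithium binaphthoxide catalyst in the last step.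

Key step: step 3

Assumption: the facial sense of the two catalyst-controlled steps (3 and 8) cannot be predicted with confidence for these substrates, so the acid enantiomer in step 3 is chosen to deliver the R centre; in step 8 the catalyst antipode written is the one taken to give the R centre, and the mirror-image catalyst would be used if the sense proves opposite.

**Route**

Step 1
Reactants: 1 1,3,5-tris(benzyloxy)benzene
Product: 2 2,4,6-tris(benzyloxy)benzaldehyde
Conditions: POCl3, DMF, 0 °C to rt; then ice-water
Reagents that add atoms: N,N-dimethylformamide CN(C)C=O; water O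
Why: Vilsmeier–Haack formylation, in which the chloroiminium ion attacks one of the three equivalent positions of the strongly activated trialkoxyarene and the new formyl group deactivates the ring against a second attack.

Step 2
Reactants: 2 2,4,6-tris(benzyloxy)benzaldehyde; 3 syncarpic acid
Product: 4 2-[2,4,6-tris(benzyloxy)benzylidene]-4,4,6,6-tetramethylcyclohexane-1,3,5-trione
Conditions: piperidine (20 mol %), AcOH (20 mol %), 4 Å MS, toluene, 60 °C
Reagents that add atoms: none
Why: Knoevenagel condensation through the iminium ion of 2, in which the single acidic CH2 of syncarpic acid condenses with removal of water, the two ortho benzyloxy groups shield the new alkene from a second dione, and the symmetric trione leaves no alkene geometry to control.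

Step 3
Reactants: 4 2-[2,4,6-tris(benzyloxy)benzylidene]-4,4,6,6-tetramethylcyclohexane-1,3,5-trione; 5 isobutene
Product: 6 (4R)-4-[2,4,6-tris(benzyloxy)phenyl]-2,2,6,6,8,8-hexamethyl-3,4-dihydro-2H-chromene-5,7(6H,8H)-dione
Conditions: isobutene (10 equiv, condensed), IDPi acid (imidodiphosphorimidate from two identical 3,3'-bis[3,5-bis(trifluoromethyl)phenyl]-BINOL units, two N-trifluoromethylsulfonyl groups; 5 mol %, enantiomer giving 6), CH2Cl2, −40 °C
Reagents that add atoms: none
Why: Proposed new method: the confined acid protonates (or tightly hydrogen-bonds) one of the two equivalent carbonyl groups flanking the exocyclic alkene of 4, which turns the O=C–C=CH(Ar) unit into an electron-poor 1-oxadiene with cationic character at the benzylic carbon, and isobutene adds in a concerted but strongly asynchronous inverse-demand oxa-[4+2] cycloaddition in which its CH2 carbon bonds to the benzylic carbon slightly ahead of the bond from its tertiary carbon to the carbonyl oxygen. The closest known reaction types are the thermal hetero-Diels–Alder reactions of alkylidene 1,3-diones (alkylidene syncarpic acids among them) with 1,1-disubstituted alkenes and the confined-acid-catalysed asymmetric [4+2] cycloadditions of ortho-quinone methides with simple olefins; new here is the catalytic asymmetric version on an arylidene trione with an unactivated gaseous alkene. The six-membered dihydropyran closes in the [4+2] event itself, and in the stepwise limit by capture of the tertiary cation by the enol oxygen, which gives the same ring. The single new stereocentre, the benzylic carbon (R), is set by the chiral anion, whose cavity holds the ion-paired heterodiene so that isobutene can reach one face only. The step needs Markovnikov regiochemistry, closure on oxygen and not on the arene, and cycloaddition ahead of isobutene oligomerisation: the polarity match of the nucleophilic CH2 terminus with the benzylic carbon secures the first, the benzyloxy groups on both ortho positions block Friedel–Crafts closure to an indane, and the basic push–pull carbonyl of 4 keeps the acid bound to the substrate at low temperature. An ene-type methallyl adduct from the same transition state would close to 6 under the acid, and the symmetric trione makes the two possible oxadienes identical.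

Step 4
Reactants: 6 (4R)-4-[2,4,6-tris(benzyloxy)phenyl]-2,2,6,6,8,8-hexamethyl-3,4-dihydro-2H-chromene-5,7(6H,8H)-dione
Product: 7 3-hydroxy-4,4,6,6-tetramethyl-2-{(1R)-3-methyl-1-[2,4,6-tris(benzyloxy)phenyl]butyl}cyclohex-2-ene-1,5-dione
Conditions: Et3SiH (5 equiv), CF3CO2H/CH2Cl2 (1:4), 0 °C to rt
Reagents that add atoms: none
Why: Ionic hydrogenation, in which protonation of the vinylogous ester carbonyl ionises the tertiary alkyl–oxygen bond as in the acidolysis of a tert-butyl ester and the tertiary cation is reduced irreversibly by the silane to the isobutyl group while reclosure to 6 is reversible; no bond to the stereocentre is broken, so its configuration is carried over.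

Step 5
Reactants: 7 3-hydroxy-4,4,6,6-tetramethyl-2-{(1R)-3-methyl-1-[2,4,6-tris(benzyloxy)phenyl]butyl}cyclohex-2-ene-1,5-dione
Product: 9 1-{2,4,6-tris(benzyloxy)-3-[(1R)-1-(2-hydroxy-3,3,5,5-tetramethyl-4,6-dioxocyclohex-1-en-1-yl)-3-methylbutyl]phenyl}hexan-1-one, via enol hexanoate 8 (not isolated)
Conditions: hexanoic acid (3 equiv) premixed with (CF3CO)2O (3 equiv), CH2Cl2, 0 °C to rt; then K2CO3, MeOH, 0 °C
Reagents that add atoms: hexanoic acid CCCCCC(=O)O
Why: Friedel–Crafts acylation by the mixed trifluoroacetic anhydride at one of the two equivalent free positions of the trialkoxyarene (the ketone formed deactivates the ring against a second acylation), the enol being esterified alongside to a vinylogous anhydride that mild methanolysis cleaves without touching the aryl ketone.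

Step 6
Reactants: 9 1-{2,4,6-tris(benzyloxy)-3-[(1R)-1-(2-hydroxy-3,3,5,5-tetramethyl-4,6-dioxocyclohex-1-en-1-yl)-3-methylbutyl]phenyl}hexan-1-one
Product: 10 1-{2,4,6-trihydroxy-3-[(1R)-1-(2-hydroxy-3,3,5,5-tetramethyl-4,6-dioxocyclohex-1-en-1-yl)-3-methylbutyl]phenyl}hexan-1-one
Conditions: H2 (1 atm), 10% Pd/C, EtOAc, rt
Reagents that add atoms: none
Why: Catalytic hydrogenolysis of the three aryl benzyl ethers under neutral conditions, which avoids the acid-induced cyclodehydration between a free phenol and the enol and leaves the hydrogen-bonded aryl ketone and the tetrasubstituted enol double bond unreduced.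

Step 7
Reactants: 3 syncarpic acid; 11 isobutyraldehyde
Product: 13 isobutylidene syncarpic acid, via piperidine Mannich base 12 (not isolated)
Conditions: piperidine (1.1 equiv), CH2Cl2, rt; then 1 M HCl, rt
Reagents that add atoms: none
Why: Knoevenagel condensation run through the Mannich base, in which piperidine holds the reactive alkylidene as its conjugate adduct so that no second dione can add, and acid then expels the amine.

Step 8
Reactants: 10 1-{2,4,6-trihydroxy-3-[(1R)-1-(2-hydroxy-3,3,5,5-tetramethyl-4,6-dioxocyclohex-1-en-1-yl)-3-methylbutyl]phenyl}hexan-1-one; 13 isobutylidene syncarpic acid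
Product: 14 target
Conditions: 13 (1.2 equiv), AlLi[(R)-BINOL]2 (20 mol %), 4 Å MS, THF, −20 °C
Reagents that add atoms: none
Why: Friedel–Crafts-type Michael addition of the acylphloroglucinol to the alkylidene trione at the only free ring carbon, in which the lithium binaphthoxide generates the phenoxide and the aluminium centre binds a trione carbonyl so that the isopropyl methine (R) is set under catalyst control, the existing stereocentre lying meta and remaining untouched.

**Compound list**
1 | 1,3,5-tris(benzyloxy)benzene | c1ccc(COc2cc(OCc3ccccc3)cc(OCc3ccccc3)c2)cc1 | starting material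
2 | 2,4,6-tris(benzyloxy)benzaldehyde | O=Cc1c(OCc2ccccc2)cc(OCc2ccccc2)cc1OCc1ccccc1 | intermediate
3 | syncarpic acid (2,2,4,4-tetramethylcyclohexane-1,3,5-trione) | CC1(C)C(=O)CC(=O)C(C)(C)C1=O | starting material
4 | 2-[2,4,6-tris(benzyloxy)benzylidene]-4,4,6,6-tetramethylcyclohexane-1,3,5-trione (achiral, no alkene geometry) | CC1(C)C(=O)C(=Cc2c(OCc3ccccc3)cc(OCc3ccccc3)cc2OCc2ccccc2)C(=O)C(C)(C)C1=O | intermediate
5 | isobutene (2-methylpropene) | CC(C)=C | starting material
6 | (4R)-4-[2,4,6-tris(benzyloxy)phenyl]-2,2,6,6,8,8-hexamethyl-3,4-dihydro-2H-chromene-5,7(6H,8H)-dione | C(c1ccccc1)Oc1cc(OCc2ccccc2)c([C@H]2CC(C)(C)OC3=C2C(=O)C(C)(C)C(=O)C3(C)C)c(OCc2ccccc2)c1 | intermediate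
7 | 3-hydroxy-4,4,6,6-tetramethyl-2-{(1R)-3-methyl-1-[2,4,6-tris(benzyloxy)phenyl]butyl}cyclohex-2-ene-1,5-dione | C(c1ccccc1)Oc1cc(OCc2ccccc2)c([C@@H](CC(C)C)C2=C(O)C(C)(C)C(=O)C(C)(C)C2=O)c(OCc2ccccc2)c1 | intermediate
8 | enol hexanoate of 9: 2-{(1R)-1-[2,4,6-tris(benzyloxy)-3-hexanoylphenyl]-3-methylbutyl}-4,4,6,6-tetramethyl-3,5-dioxocyclohex-1-en-1-yl hexanoate | CCCCCC(=O)c1c(OCc2ccccc2)cc(OCc2ccccc2)c([C@@H](CC(C)C)C2=C(OC(=O)CCCCC)C(C)(C)C(=O)C(C)(C)C2=O)c1OCc1ccccc1 | intermediate
9 | 1-{2,4,6-tris(benzyloxy)-3-[(1R)-1-(2-hydroxy-3,3,5,5-tetramethyl-4,6-dioxocyclohex-1-en-1-yl)-3-methylbutyl]phenyl}hexan-1-one | CCCCCC(=O)c1c(OCc2ccccc2)cc(OCc2ccccc2)c([C@@H](CC(C)C)C2=C(O)C(C)(C)C(=O)C(C)(C)C2=O)c1OCc1ccccc1 | intermediate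
10 | 1-{2,4,6-trihydroxy-3-[(1R)-1-(2-hydroxy-3,3,5,5-tetramethyl-4,6-dioxocyclohex-1-en-1-yl)-3-methylbutyl]phenyl}hexan-1-one | CCCCCC(=O)c1c(O)cc(O)c([C@@H](CC(C)C)C2=C(O)C(C)(C)C(=O)C(C)(C)C2=O)c1O | intermediate
11 | isobutyraldehyde (2-methylpropanal) | CC(C)C=O | starting material
12 | racemic Mannich base, 3-hydroxy-4,4,6,6-tetramethyl-2-[2-methyl-1-(piperidin-1-yl)propyl]cyclohex-2-ene-1,5-dione | CC(C)C(N1CCCCC1)C1=C(O)C(C)(C)C(=O)C(C)(C)C1=O | intermediate
13 | isobutylidene syncarpic acid, 4,4,6,6-tetramethyl-2-(2-methylpropylidene)cyclohexane-1,3,5-trione | CC(C)C=C1C(=O)C(C)(C)C(=O)C(C)(C)C1=O | intermediate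
14 | 1-{2,4,6-trihydroxy-3-[(1R)-1-(2-hydroxy-3,3,5,5-tetramethyl-4,6-dioxocyclohex-1-en-1-yl)-3-methylbutyl]-5-[(1R)-1-(2-hydroxy-3,3,5,5-tetramethyl-4,6-dioxocyclohex-1-en-1-yl)-2-methylpropyl]phenyl}hexan-1-one | CCCCCC(=O)c1c(O)c([C@@H](CC(C)C)C2=C(O)C(C)(C)C(=O)C(C)(C)C2=O)c(O)c([C@H](C2=C(O)C(C)(C)C(=O)C(C)(C)C2=O)C(C)C)c1O | target

**Step count and risks**
Total: 8 steps. Longest linear sequence: 7 steps (steps 1 to 6 and step 8); step 7 is a one-step side branch.

Steps most likely to fail:

1. Step 3 (proposed new method). The push–pull heterodiene may be too weakly activated, cationic oligomerisation of isobutene may outrun the cycloaddition, or the ion pair may discriminate poorly between the two faces. The fallback sets out from 4 and returns at 7, bypassing steps 3 and 4 with known chemistry: copper-catalysed asymmetric conjugate addition of diisobutylzinc to the arylidene trione (Cu(OTf)2, BINOL N,N-bis(1-phenylethyl)phosphoramidite [diastereomer with the axis unlike both centres] of the handedness that delivers (R)-7, toluene, −30 °C; aqueous NH4Cl), a reaction type established for arylidene 1,3-dicarbonyl acceptors. It should deliver the isobutyl arm and its stereocentre in one operation and makes no new compound.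

2. Step 8. Protonation of the binaphthoxide by the acidic enol and phenols of 10 may leave an uncatalysed background addition, so that facial selectivity at the isopropyl methine is poor. The fallback sets out from 6 and returns at 14, building the second arm by addition of an isopropyl metal to a second arylidene while the pyran still masks the first enol.
   - Vilsmeier–Haack formylation of 6 (POCl3, DMF, 0 °C) should give the pyran aldehyde F3.
   - Knoevenagel condensation with 3 (piperidine/AcOH, toluene) should give the arylidene trione F4.
   - Diisopropylzinc under Cu(OTf)2 and the above phosphoramidite ligand in the handedness required for this addition (toluene, −30 °C) should give the isopropyl adduct F5, its methine set by the ligand.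
   - Et3SiH/CF3CO2H as in step 4 should open the pyran to the bis-enol F6.
   - Hexanoylation at the last free ring carbon under the conditions of step 5 should give the ketone F7.
   - Hydrogenolysis (H2, Pd/C, EtOAc) removes the three benzyl groups to give 14.

3. Step 4. Reclosure of the tertiary cation onto the enol oxygen may outcompete hydride transfer, and the acid may cleave benzyl ethers or cause ipso-protonation of the electron-rich ring with retro-Friedel–Crafts erosion of the stereocentre. The fallback sets out from 6 and returns at 7, replacing hydride capture by elimination and hydrogenation.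
   - TMSOTf and 2,6-lutidine (CH2Cl2, 0 °C) should silylate the vinylogous ester carbonyl, ionise the tertiary C–O bond and deprotonate the cation, as the same reagent pair does with tert-butyl esters, to give the ring-opened methallyl silyl enol ether F1.
   - Hydrogenation over RhCl(PPh3)3 (H2, benzene, rt), which spares aryl benzyl ethers and the tetrasubstituted silyl enol ether, should give the isobutyl silyl enol ether F2.
   - K2CO3 in methanol removes the silyl group to give 7.

**Further compounds**
F0 | step 3 | none | none
F1 | step 4 | trimethylsilyl enol ether of the ring-opened methallyl compound, 4,4,6,6-tetramethyl-2-{(1R)-3-methyl-1-[2,4,6-tris(benzyloxy)phenyl]but-3-enyl}-3-(trimethylsilyloxy)cyclohex-2-ene-1,5-dione | C(c1ccccc1)Oc1cc(OCc2ccccc2)c([C@@H](CC(C)=C)C2=C(O[Si](C)(C)C)C(C)(C)C(=O)C(C)(C)C2=O)c(OCc2ccccc2)c1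
F2 | step 4 | trimethylsilyl enol ether of 7 | C(c1ccccc1)Oc1cc(OCc2ccccc2)c([C@@H](CC(C)C)C2=C(O[Si](C)(C)C)C(C)(C)C(=O)C(C)(C)C2=O)c(OCc2ccccc2)c1
F3 | step 8 | 2,4,6-tris(benzyloxy)-3-[(4R)-2,2,6,6,8,8-hexamethyl-5,7-dioxo-3,4,5,6,7,8-hexahydro-2H-chromen-4-yl]benzaldehyde | O=Cc1c(OCc2ccccc2)cc(OCc2ccccc2)c([C@H]2CC(C)(C)OC3=C2C(=O)C(C)(C)C(=O)C3(C)C)c1OCc1ccccc1
F4 | step 8 | arylidene trione from F3 and syncarpic acid (pyran centre R) | CC1(C)C(=O)C(=Cc2c(OCc3ccccc3)cc(OCc3ccccc3)c([C@H]3CC(C)(C)OC4=C3C(=O)C(C)(C)C(=O)C4(C)C)c2OCc2ccccc2)C(=O)C(C)(C)C1=O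
F5 | step 8 | isopropyl adduct: pyran arm (R) and open isopropyl arm (R) on 1,3,5-tris(benzyloxy)benzene | c1c(OCc2ccccc2)c([C@H]2CC(C)(C)OC3=C2C(=O)C(C)(C)C(=O)C3(C)C)c(OCc2ccccc2)c([C@H](C2=C(O)C(C)(C)C(=O)C(C)(C)C2=O)C(C)C)c1OCc1ccccc1
F6 | step 8 | bis-enol: isobutyl arm (R) and isopropyl arm (R) on 1,3,5-tris(benzyloxy)benzene | c1c(OCc2ccccc2)c([C@@H](CC(C)C)C2=C(O)C(C)(C)C(=O)C(C)(C)C2=O)c(OCc2ccccc2)c([C@H](C2=C(O)C(C)(C)C(=O)C(C)(C)C2=O)C(C)C)c1OCc1ccccc1
F7 | step 8 | tri-O-benzyl derivative of the target | CCCCCC(=O)c1c(OCc2ccccc2)c([C@@H](CC(C)C)C2=C(O)C(C)(C)C(=O)C(C)(C)C2=O)c(OCc2ccccc2)c([C@H](C2=C(O)C(C)(C)C(=O)C(C)(C)C2=O)C(C)C)c1OCc1ccccc1
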